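## Retrosynthetic overview

- The chain is numbered C1 (ester carbon) to C15 (ketone methyl); the 1,2-dioxane holds C3–C6. First cut: the C8–C9 ketone bond, made by a palladium-catalysed acylative Negishi coupling of a dioxanyl-ethylzinc (fragment A) with 2,2-dimethyl-6-oxoheptanoyl chloride (fragment B).
- Fragment A: the only ring is closed by a new palladium-catalysed peroxycarbonylation of an (E)-alkenyl tertiary hydroperoxide. It forms C3–O and C1–C2 and sets C2 and C3; C1 and OMe come from CO and MeOH.
- The tertiary hydroperoxide (C6) comes from invertive H2O2 opening of an (R)-2,2-disubstituted oxetane, made by asymmetric double methylene transfer to (E)-hept-5-en-2-one (Claisen product of but-3-en-2-ol and 2-methoxypropene).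
- Fragment B: methyl isobutyrate enolate alkylation with 5-bromopent-1-ene, Wacker oxidation, saponification, acid chloride.
- Ring order: the single 1,2-dioxane ring is formed in step 4, before the fragment union in step 10.

Assumption: the (R)-binaphthoxide complex in step 2 is taken as the matched catalyst enantiomer; the mirror-image ligand is used if the sense proves opposite. For the bisoxazoline in step 4, a calibration run settles which enantiomer is matched.

## Route

Step 1
Reactants: 1 but-3-en-2-ol (racemic); 2 2-methoxypropene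
Product: 5 (5E)-hept-5-en-2-one, via mixed methyl ketal 3 (not isolated), via allyl isopropenyl ether 4 (not isolated)
Conditions: 2 (2.5 equiv), H3PO4 (0.1 mol%), neat, sealed vessel, 125 °C
Reagents that add atoms: none
Why: Acid-catalysed ketal exchange gives the allyl isopropenyl ether, which undergoes a Saucy–Marbet (ketonic Claisen) [3,3]-rearrangement through a chair with the methyl group equatorial, so the new double bond is E (about 9:1 or better) and no stereocentre is carried on.

Step 2
Reactants: 5 (5E)-hept-5-en-2-one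
Product: 7 (2R)-2-methyl-2-[(3E)-pent-3-en-1-yl]oxetane, via oxirane 6 (not isolated)
Conditions: Me2S(O)=CH2 (pre-formed salt-free THF solution, 1.2 then 1.0 equiv), LaLi3[(R)-binaphthoxide]3 (5 then 15 mol%), (2,4,6-(MeO)3C6H2)3P=O (5 then 15 mol%), 5 Å MS, THF, rt then 45 °C
Reagents that add atoms: dimethylsulfoxonium methylide, C[S+](C)(=O)[CH2-] (two CH2 units)
Why: One-pot double methylene transfer, in which a catalytic asymmetric Corey–Chaykovsky epoxidation of the methyl ketone sets C6 by catalyst-controlled face selection and the ylide then expands the epoxide at its CH2 carbon to the oxetane with retention at C6 and kinetic amplification of the ee.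

Step 3
Reactants: 7 (2R)-2-methyl-2-[(3E)-pent-3-en-1-yl]oxetane
Product: 8 (3S,6E)-3-hydroperoxy-3-methyloct-6-en-1-ol
Conditions: anhydrous H2O2 in Et2O (10 equiv), Me3SiOTf (0.2 equiv), Et2O, −78 → −20 °C
Reagents that add atoms: hydrogen peroxide, OO
Why: Lewis-acid-activated oxetane perhydrolysis, in which H2O2 opens the ring at the tertiary carbon in a borderline SN2 process with predominant inversion (R oxetane to S hydroperoxide) while the isolated E-alkene is inert.

Step 4
Reactants: 8 (3S,6E)-3-hydroperoxy-3-methyloct-6-en-1-ol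
Product: 9 methyl (2R)-2-[(3S,6S)-6-(2-hydroxyethyl)-6-methyl-1,2-dioxan-3-yl]propanoate
Conditions: Pd(OCOCF3)2 (10 mol%), the matched enantiomer of 2,2'-(propane-2,2-diyl)bis(4-tert-butyl-4,5-dihydro-1,3-oxazole) (12 mol%), 1,4-benzoquinone (1.5 equiv), CO (1 atm), MeOH/CH2Cl2 1:3, −20 → 0 °C
Reagents that add atoms: carbon monoxide, [C-]#[O+]; methanol, CO
Why: Proposed new method: peroxypalladation–methoxycarbonylation, in which the cationic divalent palladium–bisoxazoline–CO complex binds the E-alkene and the pendant hydroperoxide attacks C3 anti to palladium in a 6-exo chair (alkene equatorial, hydroxyethyl arm equatorial, C6 methyl axial, the chiral ligand reinforcing this face); CO then inserts into the C2–Pd bond with retention faster than β-hydride elimination because palladium is coordinatively saturated under CO, methanolysis of the acyl palladium gives the ester and benzoquinone reoxidises zerovalent palladium, so anti addition across the E-alkene fixes C2 (R) and C3 (S) together while C6 is untouched; the closest known reactions are the alkoxypalladation–alkoxycarbonylation of alkenols (Semmelhack type, anti addition) and the divalent-palladium cyclisation of unsaturated tertiary hydroperoxides to 1,2-dioxanes that ends in β-hydride elimination.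

Step 5
Reactants: 9 methyl (2R)-2-[(3S,6S)-6-(2-hydroxyethyl)-6-methyl-1,2-dioxan-3-yl]propanoate
Product: 11 methyl (2R)-2-[(3S,6S)-6-(2-iodoethyl)-6-methyl-1,2-dioxan-3-yl]propanoate, via mesylate 10 (not isolated)
Conditions: MsCl, Et3N, CH2Cl2, 0 °C; then NaI, acetone, 45 °C
Reagents that add atoms: sodium iodide, [Na+].[I-]; methanesulfonyl chloride, CS(=O)(=O)Cl (its atoms are in intermediate 10 only)
Why: Mesylation of the primary alcohol and Finkelstein SN2 displacement at CH2, conditions that hindered dialkyl peroxides and the ester tolerate, with only brief exposure to Et3N at 0 °C so that C2 is not epimerised and the ring is not opened by retro-oxa-Michael reaction.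

Step 6
Reactants: 12 methyl 2-methylpropanoate; 13 5-bromopent-1-ene
Product: 15 methyl 2,2-dimethylhept-6-enoate, via lithium enolate 14 (not isolated)
Conditions: LiN(iPr)2, THF, −78 °C; then 13, DMPU, −78 °C → rt
Reagents that add atoms: lithium diisopropylamide, [Li+].CC(C)[N-]C(C)C (lithium in intermediate 14 only)
Why: Ester enolate alkylation (SN2) with a primary bromide builds the quaternary C10; no stereocentre is involved.

Step 7
Reactants: 15 methyl 2,2-dimethylhept-6-enoate
Product: 16 methyl 2,2-dimethyl-6-oxoheptanoate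
Conditions: PdCl2 (10 mol%), CuCl (1 equiv), O2 (1 atm), DMF/H2O 7:1, rt
Reagents that add atoms: water, O
Why: Tsuji–Wacker oxidation converts the terminal alkene into the methyl ketone with Markovnikov selectivity, and the hindered ester is inert.

Step 8
Reactants: 16 methyl 2,2-dimethyl-6-oxoheptanoate
Product: 17 2,2-dimethyl-6-oxoheptanoic acid
Conditions: LiOH, THF/MeOH/H2O, 60 °C; then 1 M HCl
Reagents that add atoms: lithium hydroxide, [Li+].[OH-]
Why: Saponification of the hindered methyl ester needs warm LiOH, which the non-enolisable α-quaternary centre and the methyl ketone tolerate.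

Step 9
Reactants: 17 2,2-dimethyl-6-oxoheptanoic acid
Product: 18 2,2-dimethyl-6-oxoheptanoyl chloride
Conditions: (COCl)2, cat. DMF, CH2Cl2, 0 °C → rt; concentrate and use at once
Reagents that add atoms: oxalyl chloride, O=C(Cl)C(Cl)=O
Why: Vilsmeier-catalysed acid chloride formation, which leaves the ketone alone and cannot give a ketene because the α-carbon is quaternary.

Step 10
Reactants: 11 methyl (2R)-2-[(3S,6S)-6-(2-iodoethyl)-6-methyl-1,2-dioxan-3-yl]propanoate; 18 2,2-dimethyl-6-oxoheptanoyl chloride
Product: 20 diacarperoxide C, via alkylzinc iodide 19 (not isolated)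
Conditions: Zn dust (activated by BrCH2CH2Br/Me3SiCl), LiCl, THF, 25 °C; then 18 (1.2 equiv), Pd(PPh3)4 (5 mol%), THF, 0 °C → rt
Reagents that add atoms: zinc, [Zn] (in intermediate 19 only)
Why: Negishi acylation, in which LiCl-assisted zinc insertion into the primary C–I bond gives an alkylzinc that tolerates ester, ketone and the hindered dialkyl peroxide, and zerovalent palladium (oxidative addition into the C–Cl bond of 18, transmetalation, reductive elimination) forms the C8–C9 ketone bond at room temperature without touching any stereocentre.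

## Compound list

1 | but-3-en-2-ol (racemic) | C=CC(C)O | starting material
2 | 2-methoxypropene | COC(C)=C | starting material
3 | 3-[(2-methoxypropan-2-yl)oxy]but-1-ene (mixed methyl ketal, racemic) | C=CC(C)OC(C)(C)OC | intermediate
4 | 3-(prop-1-en-2-yloxy)but-1-ene (allyl isopropenyl ether, racemic) | C=CC(C)OC(C)=C | intermediate
5 | (5E)-hept-5-en-2-one | C/C=C/CCC(C)=O | intermediate
6 | (2R)-2-methyl-2-[(3E)-pent-3-en-1-yl]oxirane | C/C=C/CC[C@]1(C)CO1 | intermediate
7 | (2R)-2-methyl-2-[(3E)-pent-3-en-1-yl]oxetane | C/C=C/CC[C@]1(C)CCO1 | intermediate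
8 | (3S,6E)-3-hydroperoxy-3-methyloct-6-en-1-ol | C/C=C/CC[C@@](C)(CCO)OO | intermediate
9 | methyl (2R)-2-[(3S,6S)-6-(2-hydroxyethyl)-6-methyl-1,2-dioxan-3-yl]propanoate | COC(=O)[C@H](C)[C@@H]1CC[C@@](C)(CCO)OO1 | intermediate
10 | methyl (2R)-2-[(3S,6S)-6-[2-(methanesulfonyloxy)ethyl]-6-methyl-1,2-dioxan-3-yl]propanoate | COC(=O)[C@H](C)[C@@H]1CC[C@@](C)(CCOS(C)(=O)=O)OO1 | intermediate
11 | methyl (2R)-2-[(3S,6S)-6-(2-iodoethyl)-6-methyl-1,2-dioxan-3-yl]propanoate | COC(=O)[C@H](C)[C@@H]1CC[C@@](C)(CCI)OO1 | intermediate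
12 | methyl 2-methylpropanoate (methyl isobutyrate) | COC(=O)C(C)C | starting material
13 | 5-bromopent-1-ene | C=CCCCBr | starting material
14 | lithium 1-methoxy-2-methylprop-1-en-1-olate | COC([O-])=C(C)C.[Li+] | intermediate
15 | methyl 2,2-dimethylhept-6-enoate | COC(=O)C(C)(C)CCCC=C | intermediate
16 | methyl 2,2-dimethyl-6-oxoheptanoate | COC(=O)C(C)(C)CCCC(C)=O | intermediate
17 | 2,2-dimethyl-6-oxoheptanoic acid | OC(=O)C(C)(C)CCCC(C)=O | intermediate
18 | 2,2-dimethyl-6-oxoheptanoyl chloride | ClC(=O)C(C)(C)CCCC(C)=O | intermediate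
19 | iodo{2-[(3S,6S)-6-[(2R)-1-methoxy-1-oxopropan-2-yl]-3-methyl-1,2-dioxan-3-yl]ethyl}zinc | COC(=O)[C@H](C)[C@@H]1CC[C@@](C)(CC[Zn]I)OO1 | intermediate
20 | diacarperoxide C, methyl (2R)-2-[(3S,6S)-6-(4,4-dimethyl-3,8-dioxononyl)-6-methyl-1,2-dioxan-3-yl]propanoate | COC(=O)[C@H](C)[C@@H]1CC[C@@](C)(CCC(=O)C(C)(C)CCCC(C)=O)OO1 | target

## Step count and risks

Total step count: 10.
Longest linear sequence: 6 steps (1, 2, 3, 4, 5, 10); the fragment B branch (steps 6–9) joins at step 10.

The three steps most likely to fail: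

**Step 4 (the proposed new peroxycarbonylation).** The risks are β-hydride elimination to an alkenyl dioxane, oxidation of CO or of palladium by the hydroperoxide, syn instead of anti addition, and weak face control from C6 (the two C6 arms differ little in size). The known-chemistry fallback sets out from oxetane 7 and comes back at 9. Cross-metathesis of 7 with methyl methacrylate (second-generation Hoveyda–Grubbs catalyst, CH2Cl2, 40 °C) gives methyl (2E)-2-methyl-5-[(2R)-2-methyloxetan-2-yl]pent-2-enoate F1. The same Me3SiOTf/H2O2 opening then gives methyl (2E,6S)-6-hydroperoxy-8-hydroxy-2,6-dimethyloct-2-enoate F2. Base-mediated intramolecular peroxy-Michael addition (Et2NH, CF3CH2OH, rt) closes the dioxane. C6 stays secure, but C2 and C3 are formed with little control, so 9 has to be separated from its C2/C3 diastereomers by HPLC.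

**Step 10 (zinc insertion and acylation beside the O–O bond).** Zinc metal or zerovalent palladium with phosphine may reduce the peroxide, and the α-quaternary acid chloride may couple slowly. The fallback sets out from 11 and 18 and comes back at 20, forming C7=C8 by metathesis in place of C8–C9 by acylation. Iodide 11 is displaced by sodium 2-nitrophenylselenolate (from the diselenide and NaBH4, EtOH, 0 °C) to give methyl (2R)-2-[(3S,6S)-6-methyl-6-{2-[(2-nitrophenyl)selanyl]ethyl}-1,2-dioxan-3-yl]propanoate F3. Oxidation with 30% H2O2 in THF gives the selenoxide F4, which eliminates at rt to methyl (2R)-2-[(3S,6S)-6-ethenyl-6-methyl-1,2-dioxan-3-yl]propanoate F5. In parallel, 18 is coupled with Bu3SnCH=CH2 (PdCl2(PPh3)2, THF, 50 °C) to give 4,4-dimethylnon-1-ene-3,8-dione F6. Cross-metathesis of F5 with F6 (second-generation Hoveyda–Grubbs catalyst, CH2Cl2, 40 °C) gives methyl (2R)-2-[(3S,6S)-6-[(1E)-4,4-dimethyl-3,8-dioxonon-1-en-1-yl]-6-methyl-1,2-dioxan-3-yl]propanoate F7. Diimide reduction of the enone double bond (KO2CN=NCO2K, AcOH, MeOH/CH2Cl2, 0 °C → rt) leaves the O–O bond intact and gives 20. The metathesis at a vinyl group on a fully substituted carbon is itself slow and may need high catalyst loading.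

**Step 2 (asymmetric one-pot oxetane formation).** The two ketone substituents differ little (methyl against a CH2CH2 chain), and the ring expansion is slow. The fallback sets out from 5 and comes back at 7, taking the chirality from a Sharpless epoxidation. Horner–Wadsworth–Emmons reaction of 5 with (MeO)2P(O)CH2CO2Me (NaH, THF) gives methyl (2E,6E)-3-methylocta-2,6-dienoate F8 after removal of the 2Z isomer. Reduction with iBu2AlH gives (2E,6E)-3-methylocta-2,6-dien-1-ol F9. Sharpless epoxidation (Ti(OiPr)4, D-(−)-diethyl tartrate, tBuOOH, 4 Å MS, CH2Cl2, −20 °C) gives [(2R,3R)-3-methyl-3-[(3E)-pent-3-en-1-yl]oxiran-2-yl]methanol F10. Opening at C2 with NaAlH2(OCH2CH2OMe)2 (THF, 0 °C) gives (3R,6E)-3-methyloct-6-ene-1,3-diol F11. Treatment with n-BuLi and TsCl gives (3R,6E)-3-hydroxy-3-methyloct-6-en-1-yl 4-methylbenzenesulfonate F12, and a second equivalent of n-BuLi with warming closes it to 7 with retention at the tertiary carbon.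

## Further compounds

F1 | step 4 | methyl (2E)-2-methyl-5-[(2R)-2-methyloxetan-2-yl]pent-2-enoate | COC(=O)/C(C)=C/CC[C@]1(C)CCO1
F2 | step 4 | methyl (2E,6S)-6-hydroperoxy-8-hydroxy-2,6-dimethyloct-2-enoate | COC(=O)/C(C)=C/CC[C@@](C)(CCO)OO
F3 | step 10 | methyl (2R)-2-[(3S,6S)-6-methyl-6-{2-[(2-nitrophenyl)selanyl]ethyl}-1,2-dioxan-3-yl]propanoate | COC(=O)[C@H](C)[C@@H]1CC[C@@](C)(CC[Se]c2ccccc2[N+](=O)[O-])OO1
F4 | step 10 | methyl (2R)-2-[(3S,6S)-6-methyl-6-{2-[(2-nitrophenyl)seleninyl]ethyl}-1,2-dioxan-3-yl]propanoate (mixture at selenium) | COC(=O)[C@H](C)[C@@H]1CC[C@@](C)(CC[Se](=O)c2ccccc2[N+](=O)[O-])OO1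
F5 | step 10 | methyl (2R)-2-[(3S,6S)-6-ethenyl-6-methyl-1,2-dioxan-3-yl]propanoate | COC(=O)[C@H](C)[C@@H]1CC[C@@](C)(C=C)OO1
F6 | step 10 | 4,4-dimethylnon-1-ene-3,8-dione | C=CC(=O)C(C)(C)CCCC(C)=O
F7 | step 10 | methyl (2R)-2-[(3S,6S)-6-[(1E)-4,4-dimethyl-3,8-dioxonon-1-en-1-yl]-6-methyl-1,2-dioxan-3-yl]propanoate | COC(=O)[C@H](C)[C@@H]1CC[C@@](C)(/C=C/C(=O)C(C)(C)CCCC(C)=O)OO1
F8 | step 2 | methyl (2E,6E)-3-methylocta-2,6-dienoate | COC(=O)/C=C(\C)CC/C=C/C
F9 | step 2 | (2E,6E)-3-methylocta-2,6-dien-1-ol | OC/C=C(\C)CC/C=C/C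
F10 | step 2 | [(2R,3R)-3-methyl-3-[(3E)-pent-3-en-1-yl]oxiran-2-yl]methanol | C/C=C/CC[C@@]1(C)O[C@@H]1CO
F11 | step 2 | (3R,6E)-3-methyloct-6-ene-1,3-diol | C/C=C/CC[C@@](C)(O)CCO
F12 | step 2 | (3R,6E)-3-hydroxy-3-methyloct-6-en-1-yl 4-methylbenzenesulfonate | C/C=C/CC[C@@](C)(O)CCOS(=O)(=O)c1ccc(C)cc1
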